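**Retrosynthetic overview**
1. Endgame: BBr3 frees the catechol and the primary alcohol. The C7 carboxyl comes from ortho-lithiation/CO2 of a 5,6-dimethoxytetralin.
2. C13–C14: hydroboration and alkyl-alkyl Suzuki coupling of a C1-(but-3-en-2-yl)tetralin with a bromide made from (S)-3-bromo-2-methylpropan-1-ol, which brings C15.
3. C1–C11: iridium-catalysed branched allylation of a 4-methyl-5,6-dimethoxy-2-tetralone. The ligand sets C11, the enolisable C1 settles trans to the C4 methyl, and the C2 carbonyl is then deleted.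
4. Key bond C1–C8a: the alpha-carbon of a methyl ketone is made electrophilic as an enolonium species. The arene attacks it para to the C6 methoxy group, so two normally nucleophilic carbons are joined.
5. C4–C4a: Rh/BINAP 1,4-addition of the arylboronic acid. Ring A is bought and ring B is closed in the key step.

Locants: tetralin C1 (bears the side chain), C2, C3, C4 (bears CH3), C4a, C5 and C6 (oxygen), C7 (CO2H), C8, C8a. The side chain is C11 (CH, CH3), C12–C14, C15 (CH, CH3), C16 (CH2OH). The target is 1S,4R (trans),11S,15R.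

Assumption: the ligand antipodes in steps 1 and 5 follow the known sense of induction for the closest substrates. If a test run shows the opposite sense, the mirror-image ligand is used.

**Step 1**
Reactants: 1 2,3-dimethoxyphenylboronic acid; 2 (E)-pent-3-en-2-one
Product: 3 (4R)-4-(2,3-dimethoxyphenyl)pentan-2-one
Conditions: [Rh(OH)(cod)]2 (1.5 mol %), (S)-BINAP (3.3 mol %), 1 (2 equiv), dioxane/H2O 10:1, 40 °C
Reagents that add atoms: none
Why: Hayashi-Miyaura asymmetric 1,4-addition, in which the aryl-rhodium/(S)-BINAP species inserts the E-enone on its alpha-si face (the sense that gives (R)-3-arylbutanoates from crotonates), setting C4 as R and fixing the C4–C4a bond next to the C5 methoxy group.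

**Step 2**
Reactants: 3 (4R)-4-(2,3-dimethoxyphenyl)pentan-2-one
Product: 5 {[(4R)-4-(2,3-dimethoxyphenyl)pent-1-en-2-yl]oxy}(trimethyl)silane, via lithium enolate 4 (not isolated)
Conditions: LiN(iPr)2 (1.1 equiv), THF, −78 °C; Me3SiCl, −78 to 0 °C; pentane, filtration
Reagents that add atoms: lithium diisopropylamide, [Li]N(C(C)C)C(C)C (its lithium stays only in 4); chlorotrimethylsilane, C[Si](C)(C)Cl
Why: Kinetic enolate silylation, in which the hindered amide removes a proton from the unhindered methyl group (future C1) rather than from the beta-branched C3 methylene, and C4 is not touched.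

**Step 3 (key step)**
Reactants: 5 {[(4R)-4-(2,3-dimethoxyphenyl)pent-1-en-2-yl]oxy}(trimethyl)silane
Product: 7 (4R)-5,6-dimethoxy-4-methyl-3,4-dihydronaphthalen-2(1H)-one, via enolonium species 6 (not isolated)
Conditions: PhI(OAc)2 (1.1 equiv), BF3·OEt2 (2.2 equiv), CH2Cl2, −78 °C; slow inverse addition of 5 (final 0.01 M), −78 to −20 °C; aq NaHCO3
Reagents that add atoms: (diacetoxyiodo)benzene, CC(=O)OI(OC(C)=O)c1ccccc1 (its atoms stay only in 6)
Why: Proposed new method: BF3-activated PhI(OAc)2 turns the silyl enol ether into a discrete trivalent-iodine enolonium species whose terminal alpha-carbon C1 is electrophilic, and the tethered arene attacks it through its only free ortho position C8a (para to the C6 methoxy group) in a six-membered Friedel-Crafts-type closure with loss of PhI, the closest known reaction types being intermolecular ketone alpha-arylation via enolonium species, capture of such iodonium ketones by simple alkenes, and acid-promoted cyclisation of 1-diazo-4-arylbutan-2-ones to 2-tetralones; no stereocentre is formed and C4 is untouched.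

**Step 4**
Reactants: 8 (E)-but-2-en-1-ol
Product: 9 methyl (E)-but-2-en-1-yl carbonate
Conditions: ClCO2Me (1.2 equiv), pyridine (1.5 equiv), CH2Cl2, 0 °C
Reagents that add atoms: methyl chloroformate, COC(=O)Cl
Why: Simple O-acylation gives the linear allylic carbonate, which ionises on iridium and releases its own methoxide base.

**Step 5**
Reactants: 7 (4R)-5,6-dimethoxy-4-methyl-3,4-dihydronaphthalen-2(1H)-one; 9 methyl (E)-but-2-en-1-yl carbonate
Product: 10 (1S,4R)-1-[(2S)-but-3-en-2-yl]-5,6-dimethoxy-4-methyl-3,4-dihydronaphthalen-2(1H)-one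
Conditions: [Ir(cod)Cl]2 (2 mol %), (Ra,R,R)-(1,1'-binaphthalene-2,2'-diyl) N,N-bis(1-phenylethyl)phosphoramidite (4 mol %), 1,5,7-triazabicyclo[4.4.0]dec-5-ene (8 mol %), THF, 25 °C, argon; then DBU (0.2 equiv), 25 °C
Reagents that add atoms: none
Why: Iridium-catalysed branched-selective asymmetric allylic alkylation (Hartwig-Helmchen type), in which the arene-conjugated C1 enolate attacks the methyl-bearing allyl terminus so that the ligand fixes C11 as S, while C1 is alkylated anti to the pseudoaxial C4 methyl and, being still enolisable, is equilibrated to the trans isomer (1S), because the cis isomer would hold two pseudoaxial groups on the same ring face in a 1,4 contact.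

**Step 6**
Reactants: 10 (1S,4R)-1-[(2S)-but-3-en-2-yl]-5,6-dimethoxy-4-methyl-3,4-dihydronaphthalen-2(1H)-one
Product: 12 (1S,4R)-1-[(2S)-but-3-en-2-yl]-5,6-dimethoxy-4-methyl-1,2,3,4-tetrahydronaphthalene, via tosylhydrazone 11 (not isolated)
Conditions: TsNHNH2 (1.2 equiv), CHCl3, 4 Å sieves, 50 °C; catecholborane (2.5 equiv), −10 °C; NaOAc·3H2O, reflux
Reagents that add atoms: 4-methylbenzenesulfonohydrazide, Cc1ccc(cc1)S(=O)(=O)NN (its atoms stay only in 11)
Why: Caglioti/Kabalka-type tosylhydrazone reduction, in which hydride adds to C=N and loss of sulfinate and N2 leaves C2 as a CH2 with no new stereocentre; the conditions are too mild to isomerise or hydroborate the vinyl group, and any C1 epimerisation at the hydrazone stage again favours trans.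

**Step 7**
Reactants: 13 (S)-3-bromo-2-methylpropan-1-ol
Product: 14 (S)-(3-bromo-2-methylpropoxy)(tert-butyl)dimethylsilane
Conditions: TBSCl (1.1 equiv), imidazole (1.5 equiv), CH2Cl2, 0 to 25 °C
Reagents that add atoms: tert-butyldimethylsilyl chloride, CC(C)(C)[Si](C)(C)Cl
Why: Standard silyl protection keeps the alkoxide from cyclising to an oxetane under the basic coupling conditions and leaves the chiral-pool centre (future C15) untouched.

**Step 8**
Reactants: 12 (1S,4R)-1-[(2S)-but-3-en-2-yl]-5,6-dimethoxy-4-methyl-1,2,3,4-tetrahydronaphthalene; 14 (S)-(3-bromo-2-methylpropoxy)(tert-butyl)dimethylsilane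
Product: 16 tert-butyl({(2R,6S)-6-[(1S,4R)-5,6-dimethoxy-4-methyl-1,2,3,4-tetrahydronaphthalen-1-yl]-2-methylheptyl}oxy)dimethylsilane, via B-alkyl-9-BBN adduct 15 (not isolated)
Conditions: 9-BBN (1.2 equiv), THF, 25 °C; then 14 (1.3 equiv), NiCl2·glyme (6 mol %), trans-N,N'-dimethylcyclohexane-1,2-diamine (8 mol %), KOtBu, iBuOH, dioxane, 25 °C
Reagents that add atoms: 9-borabicyclo[3.3.1]nonane, B1C2CCCC1CCC2 (its boron and carbon atoms stay only in 15)
Why: Anti-Markovnikov hydroboration puts boron on terminal C13 and the nickel/diamine alkyl-alkyl Suzuki-Miyaura coupling joins C13 to C14 without touching C11 or C15, so C15 (R in the product by a CIP priority change only) comes unchanged from 13.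

**Step 9**
Reactants: 16 tert-butyl({(2R,6S)-6-[(1S,4R)-5,6-dimethoxy-4-methyl-1,2,3,4-tetrahydronaphthalen-1-yl]-2-methylheptyl}oxy)dimethylsilane
Product: 18 (5R,8S)-8-[(2S,6R)-7-(tert-butyldimethylsilyloxy)-6-methylheptan-2-yl]-3,4-dimethoxy-5-methyl-5,6,7,8-tetrahydronaphthalene-2-carboxylic acid, via C7 aryllithium 17 (not isolated)
Conditions: n-BuLi (2.5 equiv), TMEDA (2.5 equiv), Et2O, 0 to 25 °C; CO2, −78 to 25 °C; 1 M HCl
Reagents that add atoms: n-butyllithium, [Li]CCCC (its lithium stays only in 17); carbon dioxide, O=C=O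
Why: Directed ortho-metalation, in which the C6 methoxy group directs lithiation to C7 (the only ring C–H ortho to an OMe) and CO2 traps the aryllithium; the silyl ether and all four stereocentres are inert.

**Step 10**
Reactants: 18 (5R,8S)-8-[(2S,6R)-7-(tert-butyldimethylsilyloxy)-6-methylheptan-2-yl]-3,4-dimethoxy-5-methyl-5,6,7,8-tetrahydronaphthalene-2-carboxylic acid
Product: 19 (5R,8S)-3,4-dihydroxy-8-[(2S,6R)-7-hydroxy-6-methylheptan-2-yl]-5-methyl-5,6,7,8-tetrahydronaphthalene-2-carboxylic acid (target)
Conditions: BBr3 (6 equiv), CH2Cl2, −78 to 0 °C; then H2O, 0 to 25 °C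
Reagents that add atoms: none
Why: Lewis-acid ether cleavage, in which BBr3 (helped by chelation to the carboxyl and the first-formed phenolate) removes both aryl methyl ethers and the bromosilane/HBr chemistry takes off the silyl group, while the primary alcohol is held as its borate at or below 0 °C and no stereocentre is involved.

**Compound list**
1 | 2,3-dimethoxyphenylboronic acid | COc1cccc(B(O)O)c1OC | starting material
2 | (E)-pent-3-en-2-one | C/C=C/C(C)=O | starting material
3 | (4R)-4-(2,3-dimethoxyphenyl)pentan-2-one | C[C@H](CC(C)=O)c1cccc(OC)c1OC | intermediate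
4 | lithium (4R)-4-(2,3-dimethoxyphenyl)pent-1-en-2-olate (not isolated) | C[C@H](CC(=C)O[Li])c1cccc(OC)c1OC | intermediate
5 | {[(4R)-4-(2,3-dimethoxyphenyl)pent-1-en-2-yl]oxy}(trimethyl)silane | C[C@H](CC(=C)O[Si](C)(C)C)c1cccc(OC)c1OC | intermediate
6 | enolonium species, drawn as the O-bound acetoxy(phenyl)iodanyl enolate of 3, BF3-activated (not isolated) | C[C@H](CC(=C)OI(OC(C)=O)c1ccccc1)c1cccc(OC)c1OC | intermediate
7 | (4R)-5,6-dimethoxy-4-methyl-3,4-dihydronaphthalen-2(1H)-one | C[C@@H]1CC(=O)Cc2ccc(OC)c(OC)c21 | intermediate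
8 | (E)-but-2-en-1-ol | C/C=C/CO | starting material
9 | methyl (E)-but-2-en-1-yl carbonate | C/C=C/COC(=O)OC | intermediate
10 | (1S,4R)-1-[(2S)-but-3-en-2-yl]-5,6-dimethoxy-4-methyl-3,4-dihydronaphthalen-2(1H)-one | C=C[C@H](C)[C@@H]1C(=O)C[C@@H](C)c2c1ccc(OC)c2OC | intermediate
11 | tosylhydrazone of 10 (not isolated) | C=C[C@H](C)[C@@H]1C(=NNS(=O)(=O)c3ccc(C)cc3)C[C@@H](C)c2c1ccc(OC)c2OC | intermediate
12 | (1S,4R)-1-[(2S)-but-3-en-2-yl]-5,6-dimethoxy-4-methyl-1,2,3,4-tetrahydronaphthalene | C=C[C@H](C)[C@@H]1CC[C@@H](C)c2c1ccc(OC)c2OC | intermediate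
13 | (S)-3-bromo-2-methylpropan-1-ol | C[C@@H](CO)CBr | starting material
14 | (S)-(3-bromo-2-methylpropoxy)(tert-butyl)dimethylsilane | C[C@@H](CO[Si](C)(C)C(C)(C)C)CBr | intermediate
15 | 9-{(3S)-3-[(1S,4R)-5,6-dimethoxy-4-methyl-1,2,3,4-tetrahydronaphthalen-1-yl]butyl}-9-borabicyclo[3.3.1]nonane (not isolated) | B1(C2CCCC1CCC2)CC[C@H](C)[C@@H]1CC[C@@H](C)c2c1ccc(OC)c2OC | intermediate
16 | tert-butyl({(2R,6S)-6-[(1S,4R)-5,6-dimethoxy-4-methyl-1,2,3,4-tetrahydronaphthalen-1-yl]-2-methylheptyl}oxy)dimethylsilane | C[C@@H](CO[Si](C)(C)C(C)(C)C)CCC[C@H](C)[C@@H]1CC[C@@H](C)c2c1ccc(OC)c2OC | intermediate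
17 | C7 aryllithium of 16 (not isolated) | C[C@@H](CO[Si](C)(C)C(C)(C)C)CCC[C@H](C)[C@@H]1CC[C@@H](C)c2c1cc([Li])c(OC)c2OC | intermediate
18 | (5R,8S)-8-[(2S,6R)-7-(tert-butyldimethylsilyloxy)-6-methylheptan-2-yl]-3,4-dimethoxy-5-methyl-5,6,7,8-tetrahydronaphthalene-2-carboxylic acid | C[C@@H](CO[Si](C)(C)C(C)(C)C)CCC[C@H](C)[C@@H]1CC[C@@H](C)c2c1cc(C(=O)O)c(OC)c2OC | intermediate
19 | (5R,8S)-3,4-dihydroxy-8-[(2S,6R)-7-hydroxy-6-methylheptan-2-yl]-5-methyl-5,6,7,8-tetrahydronaphthalene-2-carboxylic acid | C[C@@H](CO)CCC[C@H](C)[C@@H]1CC[C@@H](C)c2c1cc(C(=O)O)c(O)c2O | target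

**Step count**
- Total steps: 10
- Longest linear sequence: 8 (steps 1, 2, 3, 5, 6, 8, 9, 10)

**Steps most likely to fail**

Risk 1, step 3 (enolonium ring closure).
- The trivalent-iodine reagent may oxidise the dimethoxyarene.
- The enolonium species may be intercepted by unreacted 5 to give the 1,4-diketone dimer.
- It may be captured by acetate.

The fallback keeps the same bond and the same polarity reversal but uses a different alpha-keto cation equivalent. It sets out from 3. Kinetic trifluoroacetylation (LiN(SiMe3)2, CF3CO2CH2CF3, THF, −78 °C) gives (6R)-6-(2,3-dimethoxyphenyl)-1,1,1-trifluoroheptane-2,4-dione F1. Detrifluoroacetylative diazo transfer (MsN3, Et3N, H2O, MeCN) then gives (4R)-1-diazo-4-(2,3-dimethoxyphenyl)pentan-2-one F2. CF3CO2H in CH2Cl2 at −20 °C protonates the diazo carbon, and C8a displaces N2 from the alpha-keto diazonium ion. The route is rejoined at 7.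

Risk 2, step 5 (iridium allylation).
- Methyl-substituted allyl carbonates give lower branched/linear ratios and ee than aryl-substituted ones.
- O-allylation or a second allylation may compete.
- The 2-tetralone is air-sensitive.

The fallback replaces catalyst control by a sigmatropic transfer from C4, and it sets out from 7. Heating 7 with 8 and catalytic TsOH in toluene, then xylene, with water removal gives (4R)-2-[(E)-but-2-en-1-yloxy]-5,6-dimethoxy-4-methyl-3,4-dihydronaphthalene F3. F3 undergoes a Claisen [3,3] rearrangement on the ring face anti to the C4 methyl. In the chair transition state the E-crotyl methyl and the aryl carbon are both equatorial, which gives the 1S,11S pair. The route is rejoined at 10.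

Risk 3, step 8 (alkyl-alkyl Suzuki coupling). The beta-branched primary bromide activates slowly, and the valuable partner is the borane, so protodeboronation and beta-hydride loss cost material. The fallback drops boron altogether, and it sets out from 12 and 14. A nickel-hydride reductive hydroalkylation (NiBr2·diglyme, 4,4'-di-tert-butyl-2,2'-bipyridine, (EtO)2MeSiH, Na2CO3, DMA, 25 °C) adds hydride to C12 and the alkyl group of 14 to terminal C13 in one operation. The route is rejoined at 16.

**Further compounds**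
F1 | step 3 | (6R)-6-(2,3-dimethoxyphenyl)-1,1,1-trifluoroheptane-2,4-dione | C[C@H](CC(=O)CC(=O)C(F)(F)F)c1cccc(OC)c1OC
F2 | step 3 | (4R)-1-diazo-4-(2,3-dimethoxyphenyl)pentan-2-one | C[C@H](CC(=O)C=[N+]=[N-])c1cccc(OC)c1OC
F3 | step 5 | (4R)-2-[(E)-but-2-en-1-yloxy]-5,6-dimethoxy-4-methyl-3,4-dihydronaphthalene | C/C=C/COC1=Cc2ccc(OC)c(OC)c2[C@H](C)C1
F0 | step 8 | none | none
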